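The ester C11–O bond is cut last, leaving albicanol, whose ring A is then opened at C3–C4: ring B, the C5 stereocentre and the C8 methyl come from (R)-carvone, and the gem-dimethyl carbon C4 is its isopropenyl carbon. The key step exploits exactly this feature, a quaternary C4 next to the ring-fusion carbon C5 of ring A: acid converts the isopropenyl group into the C4 cation, the 2-chloroallyl arm on C10 traps it, and one operation forms C3–C4, closes ring A trans-fused and leaves a C2 ketone. The precursor is (R)-carvone alkylated twice at C6 (methyl, then 2-chloroallyl trans to isopropenyl). C11 and the exocyclic methylene follow by carbonylation and photodeconjugation.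

Key step: step 3

Remark: bicyclic compounds carry drimane numbering (decalin C1–C10, C11 on C9, C12 on C8) and monocyclic ones carvone numbering; the target is read as the (E)-2,4-dihydroxycinnamate of (+)-albicanol, (5S,9S,10S), with 5-H and 9-H on the α-face and the C10 methyl on the β-face.

Step 1
Reactants: 1 (R)-carvone; 2 iodomethane
Product: 4 6-methylcarvone (C6 epimer mixture), via lithium dienolate 3 (not isolated)
Conditions: LiN(i-Pr)2, THF, −78 °C; MeI, −78 → 0 °C
Reagents that add atoms: iodomethane 2 (CI)
Why: Kinetic deprotonation at C6 by the hindered amide gives the cross-conjugated enolate, which is C-methylated (enolate alkylation); the new C6 centre may form as either epimer because step 2 makes it planar again.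

Step 2
Reactants: 4 6-methylcarvone; 5 2,3-dichloropropene
Product: 7 (5S,6S)-6-(2-chloroprop-2-en-1-yl)-2,6-dimethyl-5-(prop-1-en-2-yl)cyclohex-2-en-1-one, via lithium enolate 6 (not isolated)
Conditions: LiN(i-Pr)2, THF, −78 → 0 °C; 2,3-dichloropropene, HMPA, −78 °C → rt
Reagents that add atoms: 2,3-dichloropropene 5 (C=C(Cl)CCl)
Why: Enolate alkylation of the tetrasubstituted C1–C6 enolate by the allylic chloride should take place on the face opposite the neighbouring isopropenyl group, which sets the quaternary C6 (later C10) with the chloroallyl group trans and the methyl group cis to isopropenyl.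

Step 3
Reactants: 7 (5S,6S)-6-(2-chloroprop-2-en-1-yl)-2,6-dimethyl-5-(prop-1-en-2-yl)cyclohex-2-en-1-one
Product: 10 (5S,10S)-11-nordrim-7-ene-2,9-dione, via tertiary C4 cation 8 (not isolated), via chlorocarbenium ion 9 (not isolated)
Conditions: HCO2H (90% aq.), 60–80 °C
Reagents that add atoms: water (O)
Why: Markovnikov protonation of the isopropenyl group gives tertiary cation 8, whose C4 is attacked by the CH2 terminus of the 2-chloroallyl arm to form C3–C4 and the chlorine-stabilised C2 cation 9; water adds to 9 and HCl is lost, leaving the C2 ketone. The closest known reaction type is the vinyl chloride-terminated cation–olefin annulation (chloroolefin annulation), in which the chloroalkene serves as a masked ketone enol. Ring A closes in a 6-endo-trig mode with respect to the chloroalkene, through a chair in which both reacting arms are equatorial on ring B. No stereocentre is created: the trans ring fusion follows from C5 of carvone and from C10 as set in step 2. The step needs 6-endo and not 5-exo attack, which the chlorine secures by placing the positive charge on C2, and it needs ring closure to outrun loss of H5 from 8, which the intramolecular six-membered closure favours, while the quaternary C10 excludes aromatisation of ring B and the O-protonated enone stays a spectator.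

Step 4
Reactants: 10 (5S,10S)-11-nordrim-7-ene-2,9-dione
Product: 11 C2 mono-tosylhydrazone of 10
Conditions: TsNHNH2 (1.05 equiv), AcOH (cat.), EtOH, rt
Reagents that add atoms: p-toluenesulfonylhydrazide (Cc1ccc(cc1)S(=O)(=O)NN)
Why: Hydrazone condensation should occur only at the saturated C2 ketone, because the C9 carbonyl is conjugated and shielded by the quaternary C10 and the C8 methyl group.

Step 5
Reactants: 11 C2 mono-tosylhydrazone of 10
Product: 14 (5S,10S)-11-nordrim-7-en-9-one, via N-boryl hydrazine 12 (not isolated), via alkyl diazene 13 (not isolated)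
Conditions: catecholborane, CHCl3, 0 °C → rt; NaOAc·3H2O, reflux
Reagents that add atoms: none
Why: Caglioti-type tosylhydrazone reduction in its catecholborane form: B–H adds across C=N, acetate releases sulfinate to give the diazene, and loss of N2 leaves CH2 at C2, while the hindered cyclic (s-trans) enone is not expected to be reduced.

Step 6
Reactants: 14 (5S,10S)-11-nordrim-7-en-9-one
Product: 16 (5S,10S)-11-nordrim-8-en-9-yl trifluoromethanesulfonate, via lithium enolate 15 (not isolated)
Conditions: LiBH(s-Bu)3, THF, −78 °C; PhNTf2, −78 °C → rt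
Reagents that add atoms: N-phenylbis(trifluoromethanesulfonimide) (O=S(=O)(N(c1ccccc1)S(=O)(=O)C(F)(F)F)C(F)(F)F)
Why: The bulky borohydride should deliver hydride to C7 (conjugate reduction), since C7 carries only hydrogen and the carbonyl is blocked, and the regiodefined C8–C9 enolate is then O-sulfonylated (enolate trapping as enol triflate).

Step 7
Reactants: 16 (5S,10S)-11-nordrim-8-en-9-yl trifluoromethanesulfonate
Product: 17 methyl (5S,10S)-drim-8-en-11-oate
Conditions: Pd(OAc)2 (cat.), PPh3, CO (1 atm), Et3N, MeOH–DMF, 60 °C
Reagents that add atoms: carbon monoxide ([C-]#[O+]); methanol (CO)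
Why: Palladium-catalysed alkoxycarbonylation of an enol triflate: oxidative addition to zerovalent palladium formed in situ, CO insertion and methanolysis of the acyl complex attach C11 to C9.

Step 8
Reactants: 17 methyl (5S,10S)-drim-8-en-11-oate
Product: 19 methyl (5S,9S,10S)-drim-8(12)-en-11-oate (methyl albicanate), via photodienol 18 (not isolated)
Conditions: hν (254 nm, quartz), 1,2-dimethylimidazole (cat.), Et2O, 0 °C
Reagents that add atoms: none
Why: Photodeconjugation of an α,β-unsaturated ester: the excited ester takes a γ-hydrogen through a six-membered transition state from C12, the γ-carbon cis to the ester, and the base-assisted protonation of dienol 18 at C9 should occur axially on the α-face, away from the axial C10 methyl, which sets C9 with the ester equatorial (β).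

Step 9
Reactants: 19 methyl albicanate
Product: 20 (+)-albicanol
Conditions: LiAlH4, Et2O, 0 °C → rt
Reagents that add atoms: none
Why: Hydride reduction of the ester to the primary alcohol is faster than any enolisation at C9 and leaves the isolated exocyclic alkene untouched.

Step 10
Reactants: 21 (E)-2,4-dihydroxycinnamic acid
Product: 23 (E)-2,4-bis(tert-butyldimethylsilyloxy)cinnamic acid, via silyl ester 22 (not isolated)
Conditions: TBSCl (3.3 equiv), imidazole, DMF, rt; AcOH–THF–H2O (3:1:1), rt
Reagents that add atoms: tert-butyldimethylsilyl chloride (CC(C)(C)[Si](C)(C)Cl)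
Why: Exhaustive silylation followed by selective hydrolysis of the labile silyl ester, the aryl silyl ethers being stable to aqueous acetic acid.

Step 11
Reactants: 20 (+)-albicanol; 23 (E)-2,4-bis(tert-butyldimethylsilyloxy)cinnamic acid
Product: 24 albicanyl (E)-2,4-bis(tert-butyldimethylsilyloxy)cinnamate
Conditions: DCC, DMAP (cat.), CH2Cl2, 0 °C → rt, dark
Reagents that add atoms: none
Why: Steglich esterification of a primary alcohol with a cinnamic acid whose phenols are masked, under neutral conditions that keep the E-alkene and the exocyclic methylene intact.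

Step 12
Reactants: 24 albicanyl (E)-2,4-bis(tert-butyldimethylsilyloxy)cinnamate
Product: 25 albicanyl (E)-2,4-dihydroxycinnamate (CNP0233491.2)
Conditions: Bu4NF, AcOH, THF, 0 °C, dark
Reagents that add atoms: none
Why: Fluoride-mediated cleavage of both aryl silyl ethers, buffered with acetic acid so that no free phenoxide attacks the ester, and run without light to avoid E-to-Z isomerisation and coumarin formation.

Compound list
1 | (R)-(−)-carvone, (5R)-2-methyl-5-(prop-1-en-2-yl)cyclohex-2-en-1-one | CC1=CC[C@@H](C(C)=C)CC1=O | starting material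
2 | iodomethane | CI | starting material
3 | lithium dienolate of 1 (O–C1=C6, cross-conjugated) | CC1=CC[C@@H](C(C)=C)C=C1[O-].[Li+] | intermediate
4 | 6-methylcarvone, (5R)-2,6-dimethyl-5-(prop-1-en-2-yl)cyclohex-2-en-1-one, mixture of C6 epimers | CC1=CC[C@@H](C(C)=C)C(C)C1=O | intermediate
5 | 2,3-dichloropropene | C=C(Cl)CCl | starting material
6 | lithium enolate of 4 (O–C1=C6, tetrasubstituted) | CC1=CC[C@@H](C(C)=C)C(C)=C1[O-].[Li+] | intermediate
7 | (5S,6S)-6-(2-chloroprop-2-en-1-yl)-2,6-dimethyl-5-(prop-1-en-2-yl)cyclohex-2-en-1-one (chloroallyl trans, methyl cis to isopropenyl) | CC1=CC[C@@H](C(C)=C)[C@](C)(CC(Cl)=C)C1=O | intermediate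
8 | tertiary C4 carbocation formed from 7 by protonation of the isopropenyl group | CC1=CC[C@@H]([C+](C)C)[C@](C)(CC(Cl)=C)C1=O | intermediate
9 | ring-closed 2-chloro C2 carbocation (trans-decalin) | CC1=CC[C@H]2C(C)(C)C[C+](Cl)C[C@]2(C)C1=O | intermediate
10 | (5S,10S)-11-nordrim-7-ene-2,9-dione, (4aS,8aS)-2,5,5,8a-tetramethyl-4,4a,5,6,8,8a-hexahydronaphthalene-1,7-dione, trans-fused | CC1=CC[C@H]2C(C)(C)CC(=O)C[C@]2(C)C1=O | intermediate
11 | C2 mono-(p-toluenesulfonyl)hydrazone of 10 | CC1=CC[C@H]2C(C)(C)CC(=NNS(=O)(=O)c3ccc(C)cc3)C[C@]2(C)C1=O | intermediate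
12 | C2 N-(1,3,2-benzodioxaborol-2-yl)-N′-tosylhydrazine from hydroboration of 11 | CC1=CC[C@H]2C(C)(C)CC(N(B3Oc4ccccc4O3)NS(=O)(=O)c3ccc(C)cc3)C[C@]2(C)C1=O | intermediate
13 | C2 monoalkyl diazene | CC1=CC[C@H]2C(C)(C)CC(N=N)C[C@]2(C)C1=O | intermediate
14 | (5S,10S)-11-nordrim-7-en-9-one, (4aS,8aS)-2,5,5,8a-tetramethyl-4a,5,6,7,8,8a-hexahydronaphthalen-1(4H)-one | CC1=CC[C@H]2C(C)(C)CCC[C@]2(C)C1=O | intermediate
15 | lithium C8–C9 enolate from conjugate reduction of 14 | CC1=C([O-])[C@@]2(C)CCCC(C)(C)[C@@H]2CC1.[Li+] | intermediate
16 | (4aS,8aS)-2,5,5,8a-tetramethyl-3,4,4a,5,6,7,8,8a-octahydronaphthalen-1-yl trifluoromethanesulfonate | CC1=C(OS(=O)(=O)C(F)(F)F)[C@@]2(C)CCCC(C)(C)[C@@H]2CC1 | intermediate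
17 | methyl (5S,10S)-drim-8-en-11-oate, methyl (4aS,8aS)-2,5,5,8a-tetramethyl-3,4,4a,5,6,7,8,8a-octahydronaphthalene-1-carboxylate | CC1=C(C(=O)OC)[C@@]2(C)CCCC(C)(C)[C@@H]2CC1 | intermediate
18 | photodienol of 17 (C9=C11 ketene hemiacetal, C8=C12 methylene) | C=C1CC[C@H]2C(C)(C)CCC[C@]2(C)C1=C(O)OC | intermediate
19 | methyl albicanate, methyl (1S,4aS,8aS)-5,5,8a-trimethyl-2-methylidenedecahydronaphthalene-1-carboxylate | C=C1CC[C@H]2C(C)(C)CCC[C@]2(C)[C@H]1C(=O)OC | intermediate
20 | (+)-albicanol, [(1S,4aS,8aS)-5,5,8a-trimethyl-2-methylidenedecahydronaphthalen-1-yl]methanol | C=C1CC[C@H]2C(C)(C)CCC[C@]2(C)[C@H]1CO | intermediate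
21 | (E)-2,4-dihydroxycinnamic acid | O=C(O)/C=C/c1ccc(O)cc1O | starting material
22 | tert-butyldimethylsilyl (E)-2,4-bis(tert-butyldimethylsilyloxy)cinnamate | CC(C)(C)[Si](C)(C)OC(=O)/C=C/c1ccc(O[Si](C)(C)C(C)(C)C)cc1O[Si](C)(C)C(C)(C)C | intermediate
23 | (E)-2,4-bis(tert-butyldimethylsilyloxy)cinnamic acid | O=C(O)/C=C/c1ccc(O[Si](C)(C)C(C)(C)C)cc1O[Si](C)(C)C(C)(C)C | intermediate
24 | albicanyl (E)-2,4-bis(tert-butyldimethylsilyloxy)cinnamate | C=C1CC[C@H]2C(C)(C)CCC[C@]2(C)[C@H]1COC(=O)/C=C/c1ccc(O[Si](C)(C)C(C)(C)C)cc1O[Si](C)(C)C(C)(C)C | intermediate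
25 | [(1S,4aS,8aS)-5,5,8a-trimethyl-2-methylidenedecahydronaphthalen-1-yl]methyl (2E)-3-(2,4-dihydroxyphenyl)prop-2-enoate | C=C1CC[C@H]2C(C)(C)CCC[C@]2(C)[C@H]1COC(=O)/C=C/c1ccc(O)cc1O | target

Total steps: 12. Longest linear sequence: 11 steps (steps 1–9, 11 and 12); step 10 is a one-step side branch.

Steps most likely to fail

Step 3. The tertiary cation may lose H5 and scramble the ring-fusion centre, or be captured by solvent faster than the weakly nucleophilic chloroalkene attacks it. The fallback replaces the chloroalkene by a ketone enol and sets out from 4. Enolate 6 is alkylated with allyl bromide, again trans to isopropenyl, to give 6-allyl-6-methylcarvone F1. Wacker oxidation of the monosubstituted alkene (PdCl2, CuCl, O2, DMF–H2O) leaves the isopropenyl group and gives the acetonyl diketone F2. Catalytic CF3SO3H in CH2Cl2, or HCO2H, then closes ring A by capture of the protonated isopropenyl group by the enol of the methyl ketone, forming the same C3–C4 bond. The C9 carbonyl is a poor aldol acceptor because it is conjugated and hindered. The fallback returns to the route at 10.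

Step 8. Hydrogen abstraction may occur from C7 instead of C12, the dienol may revert to the conjugated ester, or protonation at C9 may show poor facial selectivity. The fallback uses a ground-state dienolate and sets out from 17. LiN(i-Pr)2 with HMPA in THF at −78 °C removes a proton from C12, the γ-carbon syn to the ester, to give the lithium dienolate F3. Kinetic protonation with AcOH at −78 °C at C9 from the α-face returns to the route at 19.

Step 2. The hindered tetrasubstituted enolate may react sluggishly with the poorly electrophilic allylic chloride, allowing proton exchange, O-alkylation and erosion of facial selectivity. The fallback moves the C–C bond formation to a palladium π-allyl intermediate and sets out from 4. Enolate 6 is acylated on oxygen with 2-chloroallyl chloroformate (THF–TMEDA, −78 °C) to give the 2-chloroallyl enol carbonate F4. Pd2(dba)3 and PPh3 in THF at rt (zerovalent palladium; decarboxylative Tsuji–Trost allylation, the vinyl chloride being inert to oxidative addition under these conditions) regenerate the enolate next to the 2-chloroallyl palladium cation, which should again bond anti to the isopropenyl group. The fallback returns to the route at 7.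

Further compounds
F1 | step 3 | (5S,6S)-2,6-dimethyl-6-(prop-2-en-1-yl)-5-(prop-1-en-2-yl)cyclohex-2-en-1-one (6-allyl-6-methylcarvone, allyl trans to isopropenyl) | CC1=CC[C@@H](C(C)=C)[C@](C)(CC=C)C1=O
F2 | step 3 | (5S,6S)-2,6-dimethyl-6-(2-oxopropyl)-5-(prop-1-en-2-yl)cyclohex-2-en-1-one (acetonyl diketone) | CC1=CC[C@@H](C(C)=C)[C@](C)(CC(C)=O)C1=O
F3 | step 8 | lithium dienolate of 17 (O–C11=C9, C8=C12) | C=C1CC[C@H]2C(C)(C)CCC[C@]2(C)C1=C([O-])OC.[Li+]
F4 | step 2 | 2-chloroallyl enol carbonate of 4 (carbonate on the C1 oxygen, C1=C6) | CC1=CC[C@@H](C(C)=C)C(C)=C1OC(=O)OCC(Cl)=C
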